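The constants used here are invented; no experiment stands behind them.

I decide to follow one number, f, the Yx left as a fraction of its charge, since the ring closure is first order in it and the dimerisation second order.

    Yx → Ze (k1 = 0.065 h⁻¹)
    2 Yx → Qi (k2 = 0.017 L mol⁻¹ h⁻¹)
    Yx + Qi → Uv (k3 = 0.013 L mol⁻¹ h⁻¹)
    Qi → Xa (k4 = 0.087 h⁻¹)
    Ze ⇌ Jy (K5 = 0.38, k5 = 0.063 h⁻¹)
    Yx ⇌ Kj (K6 = 1.6, k6 = 0.031 h⁻¹)

| setting | oak | maple |
|---|---|---|
| Yx | 2.0 M | 2.0 M |
| time | 30 h |  |
| remark | everything together in a closed stirred flask, run for 30 h | one stirred flow tank at steady state, fed with the mixture as stated, mean residence time 30 h |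

- the set-up with the highest share of Ze in all that became Ze or Qi or Uv or Xa or Jy, at the outlet or at the end ("none" if the first two lie within 2 percentage points) (oak / maple / none)
- share of Ze in all that became Ze or Qi or Uv or Xa or Jy, at the outlet or at the end, oak
- share of Ze in all that became Ze or Qi or Uv or Xa or Jy, at the outlet or at the end, maple

- in percentages every species weighs as the Yx in it: one Qi or Xa counts as two
- in percentages every species weighs as the Yx in it: one Uv counts as three
- two of one species on the left: rate k times its square, two consumed each time
- the stated concentrations are those of everything mixed, before any reaction; amounts are the same in each set-up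
- run time (oak): 30 h

The ring side (Ze, Jy) draws Yx at 0.065 h⁻¹ times f, and the chain side (Qi, Uv, Xa) draws it at 0.0680 h⁻¹ times f squared. Their ratio, the selectivity factor, is f*/f, where the crossover fraction f* = 0.956 is the f at which the two draws are equal. I leave Uv's extra Yx out of this count.

In oak the half-life of Yx by ring closure, 11 h, is shorter than the run of 30 h, so I let f fall from one to zero; keeping Kj out is a simplification of mine. My first way integrates the ring share f*/(f*+f) along that path, which gives f* times the logarithm of one plus its inverse, 0.684. My second way reads the same share at the midpoint of that path, f = 0.5, and gives 0.657. The two part, the first being higher, and the second cheats: this share is curved in f, so its mean between one and zero differs from its value at the midpoint. Ze and Jy relax with a half-life of 3.03 h, shorter than the run, so in oak I give Ze 0.725 of the ring side, and oak comes to 49.6 %.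

Maple holds one f. With Kj standing at 0.588 of Yx, the Yx balance of maple says that one equals 3.54 f plus 2.04 f squared. So f = 0.247, lower than f*, and the ring share is 0.794. Jy stands at 0.316 of Ze, so Ze holds 0.760 of the ring side, and maple comes to 60.3 %. I commit to maple.

The forecast names maple, with 49.1 % for oak and 60.1 % for maple: “The flow tank wins because low Yx suppresses the second-order dimerisation.”

The flasks give 49.1 % for oak and 60.1 % for maple, so maple leads. At the end of oak, 6.07 % of the charge is still Yx and 16.4 % stands as Kj, whereas my integral ran f to zero. A flask like oak charged with 0.80 M of Yx has its crossover fraction at 2.39, the same two factors give 60.5 %, and that flask reads 61.1 %.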